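Kukoamine A is cut at both C(=O)–CH2 bonds of its two terminal amides. Each amide carbonyl carbon carries a CH2–CH2 chain ending in a catechol benzene ring, the pattern left when a carbamoyl radical adds to the CH2 terminus of a vinylarene. One photoredox operation decarboxylates a spermine-derived bis-oxamic acid twice and joins both carbonyl carbons to 3,4-diacetoxystyrene, forming two C–C bonds, no ring and no stereocentre. The precursor is spermine with Boc groups on the inner nitrogens N4 and N9 and an oxamic acid (NH–CO–CO2H) on each terminal nitrogen; acid then strips Boc and acetate together.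

Key step: step 4

Remark: protonation states are not numbered separately, so 13 is listed with the free-base SMILES of the target although step 5 delivers it as the bis(hydrochloride) salt, the form in which this air-sensitive catechol amine is best kept.

Step 1
Reactants: 1 spermine; 2 ethyl trifluoroacetate; 3 di-tert-butyl dicarbonate
Product: 6 N4,N9-bis(tert-butoxycarbonyl)spermine, via bis-trifluoroacetamide 4 (not isolated), via tetra-protected spermine 5 (not isolated)
Conditions: CF3CO2Et (2.05 equiv), MeOH, −78 → 0 °C; Boc2O (2.5 equiv), 0 °C → rt; conc. aq. NH3, rt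
Reagents that add atoms: di-tert-butyl dicarbonate, CC(C)(C)OC(=O)OC(=O)OC(C)(C)C (ethyl trifluoroacetate, CCOC(=O)C(F)(F)F, adds atoms only to 4 and 5)
Why: Chemoselective aminolysis of ethyl trifluoroacetate by the unhindered primary amines at low temperature, carbamate formation at the two remaining secondary amines with Boc2O, and ammonolysis of the electron-poor trifluoroacetamides (to which Boc carbamates are inert, while excess Boc2O is scavenged by ammonia) form a standard one-pot orthogonal protection sequence for linear polyamines.

Step 2
Reactants: 6 N4,N9-bis(tert-butoxycarbonyl)spermine; 7 ethyl chlorooxoacetate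
Product: 8 N1,N12-bis(ethoxyoxalyl)-N4,N9-bis(tert-butoxycarbonyl)spermine (the diethyl bis-oxamate)
Conditions: ClCOCO2Et (2.2 equiv), Et3N (2.5 equiv), CH2Cl2, −10 °C → rt
Reagents that add atoms: ethyl chlorooxoacetate, CCOC(=O)C(=O)Cl
Why: Schotten–Baumann-type N-acylation in which the acid chloride carbonyl of 7 is far more electrophilic than its ester carbonyl, so each primary amine of 6 becomes an ethyl oxamate while the Boc carbamates stay untouched.

Step 3
Reactants: 8 N1,N12-bis(ethoxyoxalyl)-N4,N9-bis(tert-butoxycarbonyl)spermine
Product: 9 N1,N12-bis(carboxycarbonyl)-N4,N9-bis(tert-butoxycarbonyl)spermine (the bis-oxamic acid)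
Conditions: LiOH·H2O (2.5 equiv), THF/H2O 3:1, 0 °C → rt; then cold 1 M HCl to pH 3, EtOAc extraction
Reagents that add atoms: lithium hydroxide, [Li+].[OH-]
Why: Ester saponification by acyl–oxygen cleavage, fast at 0 °C because the oxamate ester is activated by the neighbouring amide carbonyl, under conditions that leave the Boc carbamates and the oxamide C–N bond intact, with brief cold acidification liberating the diacid without Boc loss.

Step 4
Reactants: 9 N1,N12-bis(carboxycarbonyl)-N4,N9-bis(tert-butoxycarbonyl)spermine; 10 3,4-diacetoxystyrene (3 equiv)
Product: 12 N4,N9-bis(tert-butoxycarbonyl)-N1,N12-bis[3-(3,4-diacetoxyphenyl)propanoyl]spermine (tetra-O-acetyl-N4,N9-di-Boc-kukoamine A), via mono-adduct acid 11 (not isolated)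
Conditions: 4CzIPN (2,4,5,6-tetra(carbazol-9-yl)isophthalonitrile, 5 mol %), 2,4,6-triisopropylbenzenethiol (20 mol %), Cs2CO3 (5 mol %), degassed DMF (0.05 M in 9), 450 nm LEDs, rt, argon
Reagents that add atoms: none
Why: Proposed new method: catalytic Cs2CO3 converts part of 9 into its oxamate, which is oxidised by photoexcited 4CzIPN and loses CO2 to give a nucleophilic sigma-type carbamoyl radical; this adds to the unsubstituted CH2 terminus of 10, the benzylic radical so formed abstracts hydrogen from the arenethiol, and the thiyl radical is reduced by the 4CzIPN radical anion to thiolate, which deprotonates the next oxamic acid, so that both termini react in turn through 11. The closest known reaction types are the photoredox decarboxylative Giese-type hydrocarbamoylation of electron-poor alkenes with oxamic acids and the thiol-cocatalysed anti-Markovnikov hydrofunctionalisation of styrenes; their combination on a vinylarene, twice in one molecule, is the unproven part. No ring is closed and no stereocentre is formed. The step needs anti-Markovnikov regioselectivity, which the aryl-stabilised benzylic radical secures, and termination by hydrogen-atom transfer instead of styrene oligomerisation, which the thiol secures, while the excess of 10 and the low thiol loading should let the carbamoyl radical be captured by the alkene before it is reduced to a formamide. The acetates hold the arene, and the Boc groups hold the inner nitrogens, beyond the oxidising reach of the photocatalyst, so only the carboxylate is oxidised; running the free diacid with only catalytic base keeps the thiolate protonated and the aryl acetates intact.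

Step 5
Reactants: 12 N4,N9-bis(tert-butoxycarbonyl)-N1,N12-bis[3-(3,4-diacetoxyphenyl)propanoyl]spermine
Product: 13 kukoamine A, N1,N12-bis[3-(3,4-dihydroxyphenyl)propanoyl]spermine, obtained as its bis(hydrochloride)
Conditions: 1.25 M HCl in MeOH (large excess), argon, 0 °C → rt (40 °C if needed); evaporation, trituration with Et2O
Reagents that add atoms: none
Why: Acidolysis of the two Boc carbamates and acid-catalysed transesterification of the four aryl acetates to methyl acetate run together in anhydrous methanolic HCl, in which the secondary amides are inert, methanol intercepts the tert-butyl cation before it can alkylate the catechol rings, and the acidic oxygen-free medium protects the catechols from autoxidation.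

Compound list
1 | spermine | NCCCNCCCCNCCCN | starting material
2 | ethyl trifluoroacetate | CCOC(=O)C(F)(F)F | starting material
3 | di-tert-butyl dicarbonate | CC(C)(C)OC(=O)OC(=O)OC(C)(C)C | starting material
4 | N1,N12-bis(trifluoroacetyl)spermine | O=C(NCCCNCCCCNCCCNC(=O)C(F)(F)F)C(F)(F)F | intermediate (not isolated)
5 | N1,N12-bis(trifluoroacetyl)-N4,N9-bis(tert-butoxycarbonyl)spermine | O=C(NCCCN(C(=O)OC(C)(C)C)CCCCN(C(=O)OC(C)(C)C)CCCNC(=O)C(F)(F)F)C(F)(F)F | intermediate (not isolated)
6 | N4,N9-bis(tert-butoxycarbonyl)spermine | NCCCN(C(=O)OC(C)(C)C)CCCCN(C(=O)OC(C)(C)C)CCCN | intermediate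
7 | ethyl chlorooxoacetate | CCOC(=O)C(=O)Cl | starting material
8 | N1,N12-bis(ethoxyoxalyl)-N4,N9-bis(tert-butoxycarbonyl)spermine | CCOC(=O)C(=O)NCCCN(C(=O)OC(C)(C)C)CCCCN(C(=O)OC(C)(C)C)CCCNC(=O)C(=O)OCC | intermediate
9 | N1,N12-bis(carboxycarbonyl)-N4,N9-bis(tert-butoxycarbonyl)spermine | O=C(O)C(=O)NCCCN(C(=O)OC(C)(C)C)CCCCN(C(=O)OC(C)(C)C)CCCNC(=O)C(=O)O | intermediate
10 | 3,4-diacetoxystyrene | C=Cc1ccc(OC(C)=O)c(OC(C)=O)c1 | starting material
11 | N1-[3-(3,4-diacetoxyphenyl)propanoyl]-N12-(carboxycarbonyl)-N4,N9-bis(tert-butoxycarbonyl)spermine (mono-adduct acid) | CC(=O)Oc1ccc(CCC(=O)NCCCN(C(=O)OC(C)(C)C)CCCCN(C(=O)OC(C)(C)C)CCCNC(=O)C(=O)O)cc1OC(C)=O | intermediate (not isolated)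
12 | N4,N9-bis(tert-butoxycarbonyl)-N1,N12-bis[3-(3,4-diacetoxyphenyl)propanoyl]spermine | CC(=O)Oc1ccc(CCC(=O)NCCCN(C(=O)OC(C)(C)C)CCCCN(C(=O)OC(C)(C)C)CCCNC(=O)CCc2ccc(OC(C)=O)c(OC(C)=O)c2)cc1OC(C)=O | intermediate
13 | kukoamine A (no stereocentres) | O=C(CCc1ccc(O)c(O)c1)NCCCNCCCCNCCCNC(=O)CCc1ccc(O)c(O)c1 | target

Total step count: 5
Longest linear sequence: 5 steps (1 → 6 → 8 → 9 → 12 → 13)

Steps most likely to fail

1. Step 4 (bears the label "Proposed new method:"). The second hydrocarbamoylation may stall at 11. The carbamoyl radical may be reduced by the thiol before it meets the alkene, leaving formamide ends. The styrene may be lost to oligomerisation or thiol–ene addition. Thiolate may also strip aryl acetates. The fallback uses known chemistry, sets out from 6 and comes back at 12, so that steps 2 and 3 are not needed. Commercial 3-(3,4-dihydroxyphenyl)propanoic acid (O=C(O)CCc1ccc(O)c(O)c1) would be acetylated with Ac2O in pyridine and worked up with water to give 3-(3,4-diacetoxyphenyl)propanoic acid F1. Oxalyl chloride and catalytic DMF in CH2Cl2 would turn this into 3-(3,4-diacetoxyphenyl)propanoyl chloride F2. F2 (2.1 equiv) would then acylate both primary amines of 6 with Et3N in CH2Cl2 at −20 °C, where acid chloride aminolysis should far outrun aminolysis of the aryl acetates, giving 12.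

2. Step 5. Methanolysis of the four aryl acetates may lag behind Boc cleavage and leave partly acetylated salts that are hard to separate. The catechol rings may be tert-butylated, or may autoxidise during isolation of the polar product. The fallback sets out from 12 and comes back at 13, replacing the single acidic operation by two orthogonal ones with a neutral, chromatographable intermediate. Hydrazine hydrate in THF/MeOH at 0 °C under argon should cleave only the aryl acetates by nucleophilic deacylation, giving N4,N9-bis(tert-butoxycarbonyl)kukoamine A F3. Anhydrous 4 M HCl in dioxane at 0 °C → rt should then remove the Boc groups and precipitate 13 as its bis(hydrochloride).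

3. Step 1. Discrimination between primary and secondary amines in the trifluoroacetylation may be imperfect, and incomplete removal of the trifluoroacetyl groups would add to a mixture of polar, partially protected polyamines that resists separation. The fallback builds the protected tetraamine from smaller pieces instead of differentiating the nitrogens of spermine. It sets out from 3, with commercial 1,4-diaminobutane (NCCCCN) and acrylonitrile (C=CC#N) in place of 1, and comes back at 6. Twofold aza-Michael addition of the diamine to acrylonitrile (2 equiv, EtOH, 0 °C → rt) should give N,N'-bis(2-cyanoethyl)butane-1,4-diamine F4. Boc2O in CH2Cl2 should cap its two secondary amines to give N,N'-bis(tert-butoxycarbonyl)-N,N'-bis(2-cyanoethyl)butane-1,4-diamine F5. Hydrogenation of both nitriles over Raney Ni (H2, NH3 in EtOH) should then deliver 6.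

Further compounds
F1 | step 4 | 3-(3,4-diacetoxyphenyl)propanoic acid | CC(=O)Oc1ccc(CCC(=O)O)cc1OC(C)=O
F2 | step 4 | 3-(3,4-diacetoxyphenyl)propanoyl chloride | CC(=O)Oc1ccc(CCC(=O)Cl)cc1OC(C)=O
F3 | step 5 | N4,N9-bis(tert-butoxycarbonyl)kukoamine A | O=C(CCc1ccc(O)c(O)c1)NCCCN(C(=O)OC(C)(C)C)CCCCN(C(=O)OC(C)(C)C)CCCNC(=O)CCc1ccc(O)c(O)c1
F4 | step 1 | N,N'-bis(2-cyanoethyl)butane-1,4-diamine | N#CCCNCCCCNCCC#N
F5 | step 1 | N,N'-bis(tert-butoxycarbonyl)-N,N'-bis(2-cyanoethyl)butane-1,4-diamine | N#CCCN(C(=O)OC(C)(C)C)CCCCN(C(=O)OC(C)(C)C)CCC#N
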